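The synthesis rests on the C6–C7 bond of the C6(OH)–C7(Me)–C8(=O) aldol unit (C1 = carboxyl carbon, C24 = lactone carbonyl). A reagent-controlled boron aldol joins the complete C7–C24 ethyl ketone, already carrying both dienes, the dihydropyranone ring and the C9 CH2OTBS arm, to the C1–C6 aldehyde ester. This single operation completes the carbon skeleton and sets C6 and C7; only one fluoride deprotection follows. It exploits the C8 carbonyl, whose sole unhindered enolisable site is the C7 methylene, and the adjacent C9 stereocentre, whose C10 alkenyl arm shields one enolate face. The ketone is assembled from three pieces by Stille and Suzuki couplings.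

Key step: step 25

Remark: (−)-Ipc2BOTf and (+)-Ipc2BOMe are taken as the reagents derived from (+)-α-pinene and (−)-α-pinene, respectively. The C8 carbinol configuration made in step 4 does not matter, because C8 is oxidised in step 19.

**C7–C11 fragment (steps 1–6)**

Step 1
Reactants: 1 pent-3-yn-1-ol
Product: 3 (E)-4-iodopent-3-en-1-ol, via alkenylzirconocene 2 (not isolated)
Conditions: Cp2ZrHCl (2.5 equiv), THF, rt to 40 °C; I2, 0 °C
Reagents that add atoms: iodine, II
Why: Syn-hydrozirconation of the internal alkyne, equilibrated by excess Cp2ZrHCl to the less hindered C–Zr isomer next to the methyl group, followed by iodinolysis with retention should give the E-iodide (hydrozirconation–iodination).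

Step 2
Reactants: 3 (E)-4-iodopent-3-en-1-ol
Product: 5 (E)-4-iodopent-3-enoic acid, via iodopentenal 4 (not isolated)
Conditions: TEMPO (cat.), PhI(OAc)2, MeCN/H2O, rt
Reagents that add atoms: water, O
Why: The oxoammonium oxidation (TEMPO/PhI(OAc)2) takes the primary alcohol through the aldehyde hydrate to the acid under near-neutral conditions that should leave the alkenyl iodide and the β,γ-position of the alkene unchanged.

Step 3
Reactants: 5 (E)-4-iodopent-3-enoic acid; 6 (R)-4-benzyloxazolidin-2-one
Product: 8 (R)-4-benzyl-3-[(E)-4-iodopent-3-enoyl]oxazolidin-2-one, via mixed pivalic anhydride 7 (not isolated)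
Conditions: PivCl, Et3N, THF, −20 °C; then 6, LiCl, −20 °C to rt
Reagents that add atoms: none
Why: LiCl-assisted N-acylation through the mixed anhydride needs no strong base, so the β,γ-unsaturated acyl chain should not slip into conjugation.

Step 4
Reactants: 8 (R)-4-benzyl-3-[(E)-4-iodopent-3-enoyl]oxazolidin-2-one; 9 propanal
Product: 11 (R)-4-benzyl-3-{(2R,3S)-3-hydroxy-2-[(E)-2-iodoprop-1-enyl]pentanoyl}oxazolidin-2-one, via boron dienolate 10 (not isolated)
Conditions: Bu2BOTf, Et3N, CH2Cl2, −78 to 0 °C; 9, −78 to 0 °C; H2O2, MeOH, pH 7 buffer, 0 °C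
Reagents that add atoms: none
Why: In this Evans syn aldol the Z-boron dienolate reacts at its α-carbon through a Zimmerman–Traxler chair on the face opposite the benzyl group, which sets C9 (the C8 carbinol centre is erased later).

Step 5
Reactants: 11 aldol imide
Product: 12 (2S,3S)-2-[(E)-2-iodoprop-1-enyl]pentane-1,3-diol
Conditions: LiBH4, H2O (1 equiv), Et2O, 0 °C
Reagents that add atoms: none
Why: Reductive cleavage of the imide with LiBH4 turns the acyl carbon into the C9 hydroxymethyl group and releases the auxiliary without touching the alkenyl iodide.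

Step 6
Reactants: 12 (2S,3S)-2-[(E)-2-iodoprop-1-enyl]pentane-1,3-diol
Product: 13 (3S,4S,5E)-4-[(tert-butyldimethylsilyloxy)methyl]-6-iodohept-5-en-3-ol
Conditions: TBSCl (1.05 equiv), imidazole, CH2Cl2, 0 °C
Reagents that add atoms: tert-butyldimethylsilyl chloride, CC(C)(C)[Si](C)(C)Cl
Why: Steric discrimination should let TBSCl silylate the primary hydroxyl in preference to the flanked secondary C8 hydroxyl (selective silylation).

**C12–C17 linchpin (steps 7–11)**

Step 7
Reactants: 14 (S)-4-benzyl-3-propionyloxazolidin-2-one; 15 propargyl bromide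
Product: 17 (S)-4-benzyl-3-[(R)-2-methylpent-4-ynoyl]oxazolidin-2-one, via sodium enolate 16 (not isolated)
Conditions: NaHMDS, THF, −78 °C; 15, −78 to −40 °C
Reagents that add atoms: none
Why: In this Evans asymmetric alkylation the chelated sodium Z-enolate is propargylated on the face opposite the benzyl group, which sets C15 as R.

Step 8
Reactants: 17 alkylated imide
Product: 18 (R)-2-methylpent-4-yn-1-ol
Conditions: LiBH4, H2O (1 equiv), Et2O, 0 °C
Reagents that add atoms: none
Why: Reductive removal of the auxiliary with LiBH4 proceeds without enolisation, so C15 should be kept.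

Step 9
Reactants: 18 (R)-2-methylpent-4-yn-1-ol
Product: 19 (R)-2-methylpent-4-ynal
Conditions: Dess–Martin periodinane, NaHCO3, CH2Cl2, 0 °C to rt; solution used directly
Reagents that add atoms: none
Why: The Dess–Martin oxidation is fast and non-basic, so the α-stereocentre of the volatile aldehyde should survive.

Step 10
Reactants: 19 (R)-2-methylpent-4-ynal; 20 propyltriphenylphosphonium bromide
Product: 24 (R,Z)-6-iodo-4-methyloct-5-en-1-yne, via propylidene ylide 21 (not isolated), via iodophosphonium iodide 22 (not isolated), via iodo ylide 23 (not isolated)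
Conditions: 20, n-BuLi, THF, 0 °C; I2, −78 °C; NaHMDS, −20 °C; 19, −78 °C to rt
Reagents that add atoms: iodine, II
Why: The Stork–Zhao-type Wittig olefination with the α-iodo ylide runs under kinetic control and should give the Z-iodoalkene, placing iodine cis to C15 and thereby fixing the later C16=C17 geometry.

Step 11
Reactants: 24 (R,Z)-6-iodo-4-methyloct-5-en-1-yne
Product: 25 2-[(1E,4R,5Z)-6-iodo-4-methylocta-1,5-dienyl]-4,4,5,5-tetramethyl-1,3,2-dioxaborolane
Conditions: pinacolborane, Cy2BH (10 mol %), THF, rt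
Reagents that add atoms: pinacolborane, B1OC(C)(C)C(C)(C)O1
Why: Cy2BH-catalysed syn-hydroboration places boron at the alkyne terminus to give the E-alkenylboronate, while the trisubstituted iodoalkene is too hindered to react.

**C18–C24 lactone (steps 12–16)**

Step 12
Reactants: 26 prop-2-yn-1-ol
Product: 27 (E)-3-(tributylstannyl)prop-2-en-1-ol
Conditions: Bu3SnH, AIBN (cat.), neat, 80 °C
Reagents that add atoms: tributyltin hydride, CCCC[SnH](CCCC)CCCC
Why: Radical hydrostannation under equilibrating conditions favours the E-β-stannyl allylic alcohol, which is separable from its isomers by chromatography.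

Step 13
Reactants: 27 (E)-3-(tributylstannyl)prop-2-en-1-ol
Product: 28 (E)-3-(tributylstannyl)prop-2-enal
Conditions: MnO2, CH2Cl2, rt
Reagents that add atoms: none
Why: MnO2 oxidises the allylic alcohol selectively and under neutral conditions, so protodestannylation should not occur (allylic oxidation).

Step 14
Reactants: 28 (E)-3-(tributylstannyl)prop-2-enal; 29 cis-but-2-ene
Product: 32 (1E,3R,4S)-4-methyl-1-(tributylstannyl)hexa-1,5-dien-3-ol, via crotylpotassium 30 (not isolated), via crotylborane 31 (not isolated)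
Conditions: 29, n-BuLi, KOt-Bu, THF, −78 to −45 °C; (+)-Ipc2BOMe, −78 °C; BF3·OEt2; 28, −78 °C; NaOH, H2O2, 0 °C to rt
Reagents that add atoms: none
Why: In this Brown asymmetric crotylboration the Z-crotylborane reacts through a chair transition state to give the syn adduct, and the (+)-Ipc ligands direct attack to the Re face of the aldehyde, which sets C20 and C21.

Step 15
Reactants: 32 syn homoallylic alcohol; 33 acryloyl chloride
Product: 34 (1E,3R,4S)-4-methyl-1-(tributylstannyl)hexa-1,5-dien-3-yl acrylate
Conditions: 33, i-Pr2NEt, DMAP (cat.), CH2Cl2, −20 to 0 °C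
Reagents that add atoms: none
Why: Plain O-acylation installs C23 and C24 without affecting either stereocentre.

Step 16
Reactants: 34 acrylate
Product: 35 (5S,6R)-5-methyl-6-[(E)-2-(tributylstannyl)ethenyl]-5,6-dihydro-2H-pyran-2-one
Conditions: second-generation Grubbs catalyst (H2IMes)(PCy3)Cl2Ru=CHPh (5 mol %), CH2Cl2 (dilute), reflux
Reagents that add atoms: none
Why: Ring-closing metathesis between the terminal vinyl group and the acrylate closes the six-membered cis-dihydropyranone, while the bulky 1,2-disubstituted alkenylstannane should stay out of the catalytic cycle.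

**Assembly of the C7–C24 ketone (steps 17–19)**

Step 17
Reactants: 25 iodo boronate linchpin; 35 stannyl lactone
Product: 36 (5S,6S)-6-[(1E,3Z,5R,7E)-3-ethyl-5-methyl-8-(pinacolboryl)octa-1,3,7-trienyl]-5-methyl-5,6-dihydro-2H-pyran-2-one
Conditions: Pd2(dba)3 (5 mol %), AsPh3 (20 mol %), NMP, rt to 35 °C, no base
Reagents that add atoms: none
Why: In this Stille coupling zerovalent palladium inserts into the C17–I bond and transmetalates with the alkenylstannane with retention at both alkenes, and without base or fluoride the pinacol boronate should remain a spectator.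

Step 18
Reactants: 36 trienyl boronate lactone; 13 C7–C11 alkenyl iodide
Product: 37 (5S,6S)-6-[(1E,3Z,5R,7E,9E,11S,12S)-11-(TBSOCH2)-3-ethyl-12-hydroxy-5,9-dimethyltetradeca-1,3,7,9-tetraenyl]-5-methyl-5,6-dihydro-2H-pyran-2-one
Conditions: Pd(PPh3)4 (10 mol %), TlOEt, THF/H2O (3:1), rt
Reagents that add atoms: none
Why: The TlOEt-accelerated Suzuki–Miyaura coupling joins C11 to C12 with retention of both alkene geometries quickly enough to spare the lactone, and keeping C8 at the carbinol level makes C9 non-acidic during this basic step.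

Step 19
Reactants: 37 C7–C24 alcohol
Product: 38 (5S,6S)-6-[(1E,3Z,5R,7E,9E,11S)-11-(TBSOCH2)-3-ethyl-5,9-dimethyl-12-oxotetradeca-1,3,7,9-tetraenyl]-5-methyl-5,6-dihydro-2H-pyran-2-one
Conditions: Dess–Martin periodinane, NaHCO3, CH2Cl2, 0 °C to rt
Reagents that add atoms: none
Why: The buffered Dess–Martin oxidation forms the β,γ-unsaturated ethyl ketone under non-basic conditions, so C9 should not epimerise and the C10 alkene should not move into conjugation.

**C1–C6 aldehyde (steps 20–24)**

Step 20
Reactants: 39 but-2-ynoic acid; 40 2-(trimethylsilyl)ethanol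
Product: 41 2-(trimethylsilyl)ethyl but-2-ynoate
Conditions: DCC, DMAP (cat.), CH2Cl2, 0 °C to rt
Reagents that add atoms: none
Why: The Steglich esterification installs a fluoride-labile ester under neutral conditions.

Step 21
Reactants: 42 (R)-3-bromo-2-methylpropan-1-ol
Product: 43 (R)-(3-bromo-2-methylpropoxy)(tert-butyl)dimethylsilane
Conditions: TBSCl, imidazole, CH2Cl2, rt
Reagents that add atoms: tert-butyldimethylsilyl chloride, CC(C)(C)[Si](C)(C)Cl
Why: Standard silylation masks the hydroxyl so that the bromide can be turned into an organometallic reagent.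

Step 22
Reactants: 43 silyloxy bromide; 41 2-(trimethylsilyl)ethyl but-2-ynoate
Product: 47 2-(trimethylsilyl)ethyl (S,E)-6-(tert-butyldimethylsilyloxy)-3,5-dimethylhex-2-enoate, via Grignard reagent 44 (not isolated), via alkylcopper 45 (not isolated), via alkenylcopper 46 (not isolated)
Conditions: Mg, THF; CuBr·SMe2, −40 °C; 41, −78 °C; aq NH4Cl, −78 °C
Reagents that add atoms: none
Why: Carbocupration of the ynoate is a syn addition, and protonation of the configurationally stable alkenylcopper at −78 °C should give the E-trisubstituted enoate, with C5 carried unchanged from 42.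

Step 23
Reactants: 47 silyl ether enoate
Product: 48 2-(trimethylsilyl)ethyl (S,E)-6-hydroxy-3,5-dimethylhex-2-enoate
Conditions: HF·pyridine, THF, 0 °C to rt
Reagents that add atoms: none
Why: Acidic fluoride cleaves the primary TBS ether, whereas the 2-(trimethylsilyl)ethyl ester needs free fluoride anion and should survive (selective desilylation).

Step 24
Reactants: 48 hydroxy enoate
Product: 49 2-(trimethylsilyl)ethyl (S,E)-3,5-dimethyl-6-oxohex-2-enoate
Conditions: Dess–Martin periodinane, NaHCO3, CH2Cl2, 0 °C to rt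
Reagents that add atoms: none
Why: The non-basic Dess–Martin oxidation should deliver the α-methyl aldehyde without epimerising C5.

**Union and deprotection (steps 25–26)**

Step 25
Reactants: 38 C7–C24 ethyl ketone; 49 C1–C6 aldehyde ester
Product: 51 kazusamycin A 2-(trimethylsilyl)ethyl ester with the C9 hydroxymethyl group as TBS ether, via enol borinate 50 (not isolated)
Conditions: (−)-Ipc2BOTf [from (−)-Ipc2BH, TfOH, hexane], i-Pr2NEt, CH2Cl2, −78 °C; 49, −78 to −20 °C; H2O2, MeOH, pH 7 buffer, 0 °C
Reagents that add atoms: none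
Why: Ipc2BOTf binds the C8 carbonyl and i-Pr2NEt removes a proton from the unhindered C7 methylene rather than from the tertiary, doubly flanked C9–H, giving Z-enol borinate 50, which adds to aldehyde 49 through a closed Zimmerman–Traxler chair; the closest known reaction type is the reagent-controlled syn boron aldol of α-chiral ethyl ketones with diisopinocampheylboron triflate. No ring is closed. The Z-enolate geometry translates into the C6/C7 syn relationship. The absolute sense at C7 and C6 is set by the (−)-Ipc ligands, which steer the enolate to the Si face of the aldehyde, and it should be reinforced by C9, which places its C10 alkenyl arm anti to the incoming aldehyde, its hydrogen toward boron and the non-chelating CH2OTBS arm away from the enolate oxygen, so that the C7 methyl and the C9 CH2O arm end up syn. The C5 centre of 49 distinguishes only CH3 from CH2 and exerts little bias, so enolate control should also deliver the C5/C6 syn (Felkin) triad. Chemoselectivity is needed against the dihydropyranone ring and the enoate: neither has an enolisable α-proton, esters are not enolised by this reagent pair, boron enolates do not add in conjugate fashion, and the buffered peroxide work-up should leave the electron-poor and the conjugated alkenes untouched.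

Step 26
Reactants: 51 protected aldol adduct
Product: 52 kazusamycin A
Conditions: TASF, DMF/H2O, 0 °C to rt; aq NH4Cl
Reagents that add atoms: none
Why: Fluoride from TASF cleaves the Si–O bond of the TBS ether and fragments the 2-(trimethylsilyl)ethyl ester to ethylene and Me3SiF in one operation, and its low basicity in wet DMF should spare the β-hydroxy ketone and the lactone (global fluoride deprotection).

**Compound list**

1 | pent-3-yn-1-ol | CC#CCCO | starting material
2 | (E)-alkenylzirconocene from 1 (Zr on C4, oxygen bound to a second Cp2ZrCl) | C/C(=C\CCO[Zr](Cl)(C1C=CC=C1)C1C=CC=C1)[Zr](Cl)(C1C=CC=C1)C1C=CC=C1 | intermediate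
3 | (E)-4-iodopent-3-en-1-ol | C/C(I)=C\CCO | intermediate
4 | (E)-4-iodopent-3-enal | C/C(I)=C\CC=O | intermediate
5 | (E)-4-iodopent-3-enoic acid | C/C(I)=C\CC(=O)O | intermediate
6 | (R)-4-benzyloxazolidin-2-one | O=C1N[C@H](Cc2ccccc2)CO1 | starting material
7 | (E)-4-iodopent-3-enoic pivalic anhydride | C/C(I)=C\CC(=O)OC(=O)C(C)(C)C | intermediate
8 | (R)-4-benzyl-3-[(E)-4-iodopent-3-enoyl]oxazolidin-2-one | C/C(I)=C\CC(=O)N1[C@H](Cc2ccccc2)COC1=O | intermediate
9 | propanal | CCC=O | starting material
10 | dibutylboron Z(O)-dienolate of 8 | CCCCB(CCCC)O/C(=C\C=C(/C)I)N1[C@H](Cc2ccccc2)COC1=O | intermediate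
11 | (R)-4-benzyl-3-{(2R,3S)-3-hydroxy-2-[(E)-2-iodoprop-1-enyl]pentanoyl}oxazolidin-2-one | CC[C@H](O)[C@@H](/C=C(\C)I)C(=O)N1[C@H](Cc2ccccc2)COC1=O | intermediate
12 | (2S,3S)-2-[(E)-2-iodoprop-1-enyl]pentane-1,3-diol | CC[C@H](O)[C@@H](/C=C(\C)I)CO | intermediate
13 | (3S,4S,5E)-4-[(tert-butyldimethylsilyloxy)methyl]-6-iodohept-5-en-3-ol | CC[C@H](O)[C@@H](/C=C(\C)I)CO[Si](C)(C)C(C)(C)C | intermediate
14 | (S)-4-benzyl-3-propionyloxazolidin-2-one | CCC(=O)N1[C@@H](Cc2ccccc2)COC1=O | starting material
15 | propargyl bromide | C#CCBr | starting material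
16 | sodium Z-enolate of 14 | C/C=C(\[O-])N1[C@@H](Cc2ccccc2)COC1=O.[Na+] | intermediate
17 | (S)-4-benzyl-3-[(R)-2-methylpent-4-ynoyl]oxazolidin-2-one | C#CC[C@@H](C)C(=O)N1[C@@H](Cc2ccccc2)COC1=O | intermediate
18 | (R)-2-methylpent-4-yn-1-ol | C#CC[C@@H](C)CO | intermediate
19 | (R)-2-methylpent-4-ynal | C#CC[C@@H](C)C=O | intermediate
20 | propyltriphenylphosphonium bromide | CCC[P+](c1ccccc1)(c1ccccc1)c1ccccc1.[Br-] | starting material
21 | propylidenetriphenylphosphorane | CCC=P(c1ccccc1)(c1ccccc1)c1ccccc1 | intermediate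
22 | (1-iodopropyl)triphenylphosphonium iodide | CCC(I)[P+](c1ccccc1)(c1ccccc1)c1ccccc1.[I-] | intermediate
23 | (1-iodopropylidene)triphenylphosphorane | CCC(I)=P(c1ccccc1)(c1ccccc1)c1ccccc1 | intermediate
24 | (R,Z)-6-iodo-4-methyloct-5-en-1-yne | C#CC[C@@H](C)/C=C(\I)CC | intermediate
25 | 2-[(1E,4R,5Z)-6-iodo-4-methylocta-1,5-dienyl]-4,4,5,5-tetramethyl-1,3,2-dioxaborolane | CC/C(I)=C/[C@H](C)C/C=C/B1OC(C)(C)C(C)(C)O1 | intermediate
26 | prop-2-yn-1-ol | C#CCO | starting material
27 | (E)-3-(tributylstannyl)prop-2-en-1-ol | CCCC[Sn](CCCC)(CCCC)/C=C/CO | intermediate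
28 | (E)-3-(tributylstannyl)prop-2-enal | CCCC[Sn](CCCC)(CCCC)/C=C/C=O | intermediate
29 | cis-but-2-ene | C/C=C\C | starting material
30 | (Z)-crotylpotassium | C/C=C\[CH2-].[K+] | intermediate
31 | (Z)-crotylbis[(+)-isopinocampheyl]borane | C/C=C\CB([C@H]1C[C@H]2C[C@@H]([C@@H]1C)C2(C)C)[C@H]1C[C@H]2C[C@@H]([C@@H]1C)C2(C)C | intermediate
32 | (1E,3R,4S)-4-methyl-1-(tributylstannyl)hexa-1,5-dien-3-ol (3,4-syn) | C=C[C@H](C)[C@@H](O)/C=C/[Sn](CCCC)(CCCC)CCCC | intermediate
33 | acryloyl chloride | C=CC(=O)Cl | starting material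
34 | (1E,3R,4S)-4-methyl-1-(tributylstannyl)hexa-1,5-dien-3-yl acrylate | C=C[C@H](C)[C@@H](OC(=O)C=C)/C=C/[Sn](CCCC)(CCCC)CCCC | intermediate
35 | (5S,6R)-5-methyl-6-[(E)-2-(tributylstannyl)ethenyl]-5,6-dihydro-2H-pyran-2-one (cis) | CCCC[Sn](CCCC)(CCCC)/C=C/[C@@H]1OC(=O)C=C[C@@H]1C | intermediate
36 | (5S,6S)-6-[(1E,3Z,5R,7E)-3-ethyl-5-methyl-8-(pinacolboryl)octa-1,3,7-trienyl]-5-methyl-5,6-dihydro-2H-pyran-2-one | CCC(=C/[C@H](C)C/C=C/B1OC(C)(C)C(C)(C)O1)/C=C/[C@@H]1OC(=O)C=C[C@@H]1C | intermediate
37 | C7–C24 alcohol (8S,9S,15R,20S,21S; 10E,12E,16Z,18E; C9 CH2OTBS) | CCC(=C/[C@H](C)C/C=C/C(C)=C/[C@@H](CO[Si](C)(C)C(C)(C)C)[C@@H](O)CC)/C=C/[C@@H]1OC(=O)C=C[C@@H]1C | intermediate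
38 | C7–C24 ethyl ketone (9S,15R,20S,21S; 10E,12E,16Z,18E; C9 CH2OTBS) | CCC(=C/[C@H](C)C/C=C/C(C)=C/[C@@H](CO[Si](C)(C)C(C)(C)C)C(=O)CC)/C=C/[C@@H]1OC(=O)C=C[C@@H]1C | intermediate
39 | but-2-ynoic acid | CC#CC(=O)O | starting material
40 | 2-(trimethylsilyl)ethanol | C[Si](C)(C)CCO | starting material
41 | 2-(trimethylsilyl)ethyl but-2-ynoate | CC#CC(=O)OCC[Si](C)(C)C | intermediate
42 | (R)-3-bromo-2-methylpropan-1-ol | OC[C@@H](C)CBr | starting material
43 | (R)-(3-bromo-2-methylpropoxy)(tert-butyl)dimethylsilane | CC(C)(C)[Si](C)(C)OC[C@@H](C)CBr | intermediate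
44 | Grignard reagent from 43 | CC(C)(C)[Si](C)(C)OC[C@@H](C)C[Mg]Br | intermediate
45 | alkylcopper from 44 | CC(C)(C)[Si](C)(C)OC[C@@H](C)C[Cu] | intermediate
46 | alkenylcopper syn-adduct of 45 to 41 | CC(C)(C)[Si](C)(C)OC[C@@H](C)C/C(C)=C(\[Cu])C(=O)OCC[Si](C)(C)C | intermediate
47 | 2-(trimethylsilyl)ethyl (S,E)-6-(tert-butyldimethylsilyloxy)-3,5-dimethylhex-2-enoate | CC(C)(C)[Si](C)(C)OC[C@@H](C)C/C(C)=C/C(=O)OCC[Si](C)(C)C | intermediate
48 | 2-(trimethylsilyl)ethyl (S,E)-6-hydroxy-3,5-dimethylhex-2-enoate | OC[C@@H](C)C/C(C)=C/C(=O)OCC[Si](C)(C)C | intermediate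
49 | 2-(trimethylsilyl)ethyl (S,E)-3,5-dimethyl-6-oxohex-2-enoate | O=C[C@@H](C)C/C(C)=C/C(=O)OCC[Si](C)(C)C | intermediate
50 | Z-enol bis[(−)-isopinocampheyl]borinate of 38 | CCC(=C/[C@H](C)C/C=C/C(C)=C/[C@@H](CO[Si](C)(C)C(C)(C)C)/C(OB([C@@H]1C[C@@H]2C[C@H]([C@H]1C)C2(C)C)[C@@H]1C[C@@H]2C[C@H]([C@H]1C)C2(C)C)=C/C)/C=C/[C@@H]1OC(=O)C=C[C@@H]1C | intermediate
51 | kazusamycin A 2-(trimethylsilyl)ethyl ester, C9 CH2OTBS (5S,6R,7S,9S,15R,20S,21S) | CCC(=C/[C@H](C)C/C=C/C(C)=C/[C@@H](CO[Si](C)(C)C(C)(C)C)C(=O)[C@@H](C)[C@H](O)[C@@H](C)C/C(C)=C/C(=O)OCC[Si](C)(C)C)/C=C/[C@@H]1OC(=O)C=C[C@@H]1C | intermediate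
52 | kazusamycin A | CCC(=C/[C@H](C)C/C=C/C(C)=C/[C@@H](CO)C(=O)[C@@H](C)[C@H](O)[C@@H](C)C/C(C)=C/C(=O)O)/C=C/[C@@H]1OC(=O)C=C[C@@H]1C | target

Total step count: 26.
Longest linear sequence: 10 steps (for example steps 1, 2, 3, 4, 5, 6, 18, 19, 25, 26).

**Steps most likely to fail**

Step 25. The enol borinate may discriminate its two faces too weakly, or the hindered full-length ketone may enolise slowly, which would waste the most valuable intermediate in hard-to-separate mixtures. The fallback moves the aldol to the small iodide and makes the cross-coupling the last union. It sets out from 13. Dess–Martin oxidation gives (S,E)-4-[(tert-butyldimethylsilyloxy)methyl]-6-iodohept-5-en-3-one F1. Its Z-enol borinate is added to 49 to give the iodoalkenyl aldol adduct F2. At this size the reagent antipodes and other metal enolates can be compared on scale, and the diastereomers can be separated and assigned. Suzuki coupling of F2 with 36 under the conditions of step 18 returns to the route at 51.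

Step 17. The alkenyl boronate may transmetalate or protodeboronate, and oxidative addition to the hindered Z-iodide may be slow enough for the stannane to homocouple. The fallback removes boron from the coupling. It sets out from 24 and 35, whose Stille coupling gives the terminal alkyne (5S,6S)-6-[(1E,3Z,5R)-3-ethyl-5-methylocta-1,3-dien-7-ynyl]-5-methyl-5,6-dihydro-2H-pyran-2-one F3. Cy2BH-catalysed hydroboration with pinacolborane prefers the terminal alkyne over the substituted and conjugated alkenes and returns to the route at 36.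

Step 26. The basic fluoride needed for the 2-(trimethylsilyl)ethyl ester may cause retro-aldol cleavage at C6–C7, β-elimination of the C9 hydroxymethyl group, or opening of the dihydropyranone. The fallback changes the ester so that only acidic fluoride is needed at the end. It sets out from 47.
- TBAF removes both silicon groups to give (S,E)-6-hydroxy-3,5-dimethylhex-2-enoic acid F4.
- Dess–Martin oxidation gives (S,E)-3,5-dimethyl-6-oxohex-2-enoic acid F5.
- TBSCl and imidazole give tert-butyldimethylsilyl (S,E)-3,5-dimethyl-6-oxohex-2-enoate F6.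
- The aldol of step 25 with 38 gives the bis-TBS aldol adduct F7.
- HF·pyridine in THF cleaves the silyl ester and the silyl ether together and returns to the route at 52.

Further compounds
F1 | step 25 | (S,E)-4-[(tert-butyldimethylsilyloxy)methyl]-6-iodohept-5-en-3-one | CCC(=O)[C@@H](/C=C(\C)I)CO[Si](C)(C)C(C)(C)C
F2 | step 25 | iodoalkenyl aldol adduct (C1–C11, 5S,6R,7S,9S, TMSE ester, C9 CH2OTBS) | I/C(C)=C/[C@@H](CO[Si](C)(C)C(C)(C)C)C(=O)[C@@H](C)[C@H](O)[C@@H](C)C/C(C)=C/C(=O)OCC[Si](C)(C)C
F3 | step 17 | (5S,6S)-6-[(1E,3Z,5R)-3-ethyl-5-methylocta-1,3-dien-7-ynyl]-5-methyl-5,6-dihydro-2H-pyran-2-one | CCC(=C/[C@H](C)CC#C)/C=C/[C@@H]1OC(=O)C=C[C@@H]1C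
F4 | step 26 | (S,E)-6-hydroxy-3,5-dimethylhex-2-enoic acid | OC[C@@H](C)C/C(C)=C/C(=O)O
F5 | step 26 | (S,E)-3,5-dimethyl-6-oxohex-2-enoic acid | O=C[C@@H](C)C/C(C)=C/C(=O)O
F6 | step 26 | tert-butyldimethylsilyl (S,E)-3,5-dimethyl-6-oxohex-2-enoate | O=C[C@@H](C)C/C(C)=C/C(=O)O[Si](C)(C)C(C)(C)C
F7 | step 26 | bis-TBS aldol adduct (kazusamycin A TBS ester, C9 CH2OTBS) | CCC(=C/[C@H](C)C/C=C/C(C)=C/[C@@H](CO[Si](C)(C)C(C)(C)C)C(=O)[C@@H](C)[C@H](O)[C@@H](C)C/C(C)=C/C(=O)O[Si](C)(C)C(C)(C)C)/C=C/[C@@H]1OC(=O)C=C[C@@H]1C
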